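(Readings and results were generated by integration with constants of no real substance, and the scatter is random.)

A leftover opens this problem: at 120 min the amber run still had 34.0% of its left-handed and right-handed substrate unreacted, yet its products had grown by just 6 percentage points since 50.0 min.

in all of them: left-handed substrate 1.2 M; right-handed substrate 1.2 M

|  | partner | free catalyst | remark | time |
|---|---|---|---|---|
| blue | 2 equiv | 0.25 mol% | run made earlier |  |
| amber | 2 equiv | 0.38 mol% | run made earlier |  |
| flask | 2.00 equiv | 0.5 mol% |  | 2.5 h |

| run | time / min | left-handed product / % | right-handed product / % |
|---|---|---|---|
| blue | 10.0 | 6 | 6 |
| blue | 20.0 | 10 | 16 |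
| blue | 50.0 | 20 | 24 |
| blue | 120 | 26 | 30 |
| amber | 10.0 | 7 | 10 |
| amber | 20.0 | 14 | 18 |
| amber | 50.0 | 25 | 35 |
| amber | 120 | 33 | 33 |

(standard deviation of a reading: 2 percentage points)

- free catalyst is single-handed; left-handed substrate and right-handed substrate are mirror images of each other, charged as a racemate, each of them at the stated concentration
- candidate steps: free catalyst + left-handed substrate <-> catalyst intermediate A; free catalyst + right-handed substrate <-> catalyst intermediate B; partner + catalyst intermediate A -> free catalyst + left-handed product; partner + catalyst intermediate B -> free catalyst + right-handed product; left-handed product <-> right-handed product; 2 partner -> homo dimer; partner -> decomposed reagent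
- an excess is the difference of the two amounts in percent of their sum
- an excess is below zero if the other one leads

* excess of left-handed product over right-handed product in the product at 15 min
* excess of left-handed product over right-handed product in the product at 2.5 h
* part of the left-handed substrate and right-handed substrate charged together that has reacted at 2.5 h

So count turnovers. Each turnover of the catalyst spends one partner, and 2.00 equiv on the left-handed substrate is one partner for each molecule of the two substrates together. So the part of the substrates reacted equals the part of the charged partner that has gone through the catalyst. But the candidate steps give the partner two other exits, homo dimer and decomposed reagent. If you assume that the catalyst's draw is in step with the loading, and that this draw and those losses both run first order in partner, then at the end of the partner the ratio of reacted to unreacted part grows in step with the loading. Taking the last readings as ends, the loading divided by that ratio is 0.2 mol% in the blue run and 0.2 mol% in the amber run, both readings with their scatter. Take 0.2 mol% as the break-even loading, the loading at which the catalyst takes as much partner as the two exits together. The part reacted is then the loading over the loading plus the break-even loading, so my reckoning for 0.5 mol% is 71.8%.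

The forecast gives 80% reacted, within 70% to 90%, with excesses of −15% at 15 min and −6% at 2.5 h; its reading of the runs is “That suggests the partner is being lost”. My figure is lower than the forecast's.

The flask gives −12.9% at 15 min, −0.337% at 2.5 h and 72.1% reacted.

    free catalyst + left-handed substrate ⇌ catalyst intermediate A (K = 3.80 M⁻¹, k = 100 M⁻¹ min⁻¹)
    free catalyst + right-handed substrate ⇌ catalyst intermediate B (K = 10.0 M⁻¹, k = 320 M⁻¹ min⁻¹)
    partner + catalyst intermediate A → free catalyst + left-handed product (k = 10.0 M⁻¹ min⁻¹)
    partner + catalyst intermediate B → free catalyst + right-handed product (k = 4.00 M⁻¹ min⁻¹)
    left-handed product ⇌ right-handed product (k = 0.00730 min⁻¹)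
    2 partner → homo dimer (k = 9.20 × 10⁻⁴ M⁻¹ min⁻¹)
    partner → decomposed reagent (k = 0.00930 min⁻¹)

At 0.250 h the two catalyst intermediates in this flask drew on the partner at 0.0298 min⁻¹, faster than decomposition at 0.0093 min⁻¹. At 2.5 h this flask still held, unbound, 0.26% of its charged partner, the limiting reagent, less than the 32% of its charged left-handed substrate. For the same flask with 0.12 mol% of free catalyst, the break-even loading of 0.2 mol% gives 38.0% reacted, and at 2.5 h that neighbour stands at 35.9%.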